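**Plan**

- Retrosynthesis: (a) C-3′–Br and C-4′–Cl go back, through a stereospecific 1,2-halogen interchange and two trans-diaxial openings, to the C-3′=C-4′ alkene; (b) a carbonyl carbon is placed on C-1′ and tied to the oxygen on C-3, and the resulting spiro-cyclohexene is cut at C-1′–C-2′ and C-5′–C-6′ (retro-Diels–Alder) into isoprene and an α-methylene lactone; (c) the oxane is cut at O-1–C-6 (bromoetherification), the lactone at its carbonyl (alkyne carbonylation) and the chain at C-2–C-1′ (acetylide plus α-hydroxy ketone).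
- Enabling feature: the C-3 hydroxyl is γ to C-1′ (O–C-3–C-2–C-1′), so one extra carbonyl carbon makes a five-membered α-methylene lactone on C-1′; the methyl-bearing C-4′ is para to C-1′, the pattern an isoprene cycloaddition gives.
- Forward order: C10 chain from 6-methylhept-5-en-2-one → temporary lactone → oxane → cyclohexene (last ring of the skeleton) → excision of the lactone carbonyl → halogens.
- Stereochemistry: C-3 from proline catalysis; C-2 from chelation-controlled acetylide addition; C-5 from a chair-like anti bromoetherification; C-1′ from cycloaddition on the convex face of the bicyclic lactone, kept by stereoretentive decarbonylation; C-3′ and C-4′ from substrate-controlled trans-diaxial openings relayed by the suprafacial halogen interchange.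

Key step: step 5

Assumption: L-proline is taken to give the (3R)-α-oxygenated ketone, as it does with aldehydes and cyclic ketones (D-proline would serve if the sense were opposite); atom numbers follow the target, oxane O-1, C-2 (Me, cyclohexyl), C-3 (OH), C-5 (Br), C-6 (Me2), cyclohexane C-1′ to C-6′ with Br on C-3′ and Cl on C-4′.

**Step 1**
Reactants: 1 6-methylhept-5-en-2-one
Product: 3 (3R)-3-hydroxy-6-methylhept-5-en-2-one, via aminoxy ketone 2 (not isolated)
Conditions: 1 (3 equiv), PhN=O (slow addition), L-proline (20 mol %), DMSO, rt; then CuSO4·5H2O (30 mol %), MeOH, 0 °C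
Reagents that add atoms: nitrosobenzene O=Nc1ccccc1
Why: Proline-catalysed α-aminoxylation (O-selective nitroso aldol of the more substituted enamine, the carboxylic acid guiding PhN=O to one enamine face) should set the future C-3 as R, and CuSO4 then cleaves the weak N–O bond without touching ketone or alkene.

**Step 2**
Reactants: 3 (3R)-3-hydroxy-6-methylhept-5-en-2-one, 4 ethynylmagnesium bromide
Product: 5 (3R,4R)-3,7-dimethyloct-6-en-1-yne-3,4-diol
Conditions: 4 (3 equiv), THF, −78 to 0 °C; aq NH4Cl
Reagents that add atoms: none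
Why: Cram-chelate addition: the first equivalent forms the magnesium alkoxide, magnesium bridges it to the ketone oxygen, and the acetylide adds from the side of the small α-hydrogen, which should give the (3R,4R)-diol and so the future C-2 quaternary centre.

**Step 3**
Reactants: 5 (3R,4R)-3,7-dimethyloct-6-en-1-yne-3,4-diol, 6 carbon monoxide
Product: 7 (4R,5R)-4-hydroxy-4-methyl-3-methylidene-5-(3-methylbut-2-en-1-yl)oxolan-2-one
Conditions: PdCl2(PPh3)2 (5 mol %), SnCl2 (5 mol %), CO (7 atm), MeCN, 70 °C
Reagents that add atoms: none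
Why: Palladium-catalysed cyclocarbonylation of a homopropargylic alcohol: the alkoxycarbonyl–palladium species adds syn across the alkyne and protonolysis leaves the exocyclic methylene; only the secondary hydroxyl can close a five-membered ring, so the temporary lactone masks O–C-3 and activates the future dienophile.

**Step 4**
Reactants: 7 (4R,5R)-4-hydroxy-4-methyl-3-methylidene-5-(3-methylbut-2-en-1-yl)oxolan-2-one
Product: 8 (3aR,6R,7aR)-6-bromo-3a,5,5-trimethyl-3-methylidenehexahydro-2H-furo[3,2-b]pyran-2-one
Conditions: 2,4,4,6-tetrabromocyclohexa-2,5-dien-1-one (1.1 equiv), MeNO2, 0 °C to rt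
Reagents that add atoms: 2,4,4,6-tetrabromocyclohexa-2,5-dien-1-one O=C1C(Br)=CC(Br)(Br)C=C1Br
Why: Bromoetherification (6-endo, Markovnikov at the CMe2 terminus) of the only electron-rich alkene: anti addition through a chair-like transition state with the rigid lactone carbon equatorial should place bromine equatorial and favour the (6R)-bromide, while the electron-poor methylene lactone stays inert.

**Step 5**
Reactants: 8 (3aR,6R,7aR)-6-bromo-3a,5,5-trimethyl-3-methylidenehexahydro-2H-furo[3,2-b]pyran-2-one, 9 isoprene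
Product: 10 (3R,3aR,6R,7aR)-6-bromo-3a,4′,5,5-tetramethylhexahydrospiro[furo[3,2-b]pyran-3,1′-cyclohex[3]en]-2-one
Conditions: 9 (5 equiv), Et2AlCl (30 mol %), CH2Cl2, −20 °C to rt
Reagents that add atoms: none
Why: Et2AlCl binds the lactone carbonyl and the concerted, asynchronous [4+2] cycloaddition first joins the unhindered exocyclic CH2 (future C-6′) to C-1 of isoprene and then the fully substituted α-carbon (future C-1′) to C-4 of isoprene. The closest known reaction type is the Lewis-acid-catalysed Diels–Alder reaction of α-methylene-γ-butyrolactones with 2-substituted butadienes. The cyclohexene is closed by an intermolecular [4+2] annulation in which both ring bonds (C-1′–C-2′ and C-5′–C-6′) form in one step. The only new stereocentre, spiro C-1′, is set by approach of the diene to the convex face of the cis-fused bicycle, the face of the angular methyl group and C-7a–H, which is turned away from the oxane ring and lies anti to the allylic C–O bond. The step needs para regioselectivity, secured by the match of the large HOMO coefficient at C-1 of isoprene with the large LUMO coefficient at the β-methylene carbon and raised by the Lewis acid, and it needs chemoselectivity, secured because the methylene lactone is the only activated alkene.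

**Step 6**
Reactants: 10 (3R,3aR,6R,7aR)-6-bromo-3a,4′,5,5-tetramethylhexahydrospiro[furo[3,2-b]pyran-3,1′-cyclohex[3]en]-2-one
Product: 11 (3R,3aR,6R,7aR)-6-bromo-3a,4′,5,5-tetramethylhexahydrospiro[furo[3,2-b]pyran-3,1′-cyclohex[3]en]-2-ol (lactol, both anomers)
Conditions: i-Bu2AlH (1.1 equiv), CH2Cl2, −78 °C; aq potassium sodium tartrate
Reagents that add atoms: none
Why: Partial lactone reduction: at −78 °C the tetrahedral aluminium acetal persists until work-up and gives the lactol, the secondary bromide and the alkene being inert to the hydride.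

**Step 7**
Reactants: 11 (3R,3aR,6R,7aR)-6-bromo-3a,4′,5,5-tetramethylhexahydrospiro[furo[3,2-b]pyran-3,1′-cyclohex[3]en]-2-ol
Product: 13 (2R,3R,5R)-5-bromo-2,6,6-trimethyl-2-[(1S)-4-methylcyclohex-3-en-1-yl]oxan-3-ol, via hydroxy aldehyde 12 (not isolated)
Conditions: RhCl(PPh3)3 (1.1 equiv), PhCN, 130 °C
Reagents that add atoms: none
Why: Tsuji–Wilkinson decarbonylation of the ring-opened aldehyde: insertion into the formyl C–H bond, CO extrusion and C–H reductive elimination proceed with retention at C-1′, so the configuration from step 5 is kept while the helper carbon leaves and the C-3 hydroxyl is set free.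

**Step 8**
Reactants: 13 (2R,3R,5R)-5-bromo-2,6,6-trimethyl-2-[(1S)-4-methylcyclohex-3-en-1-yl]oxan-3-ol
Product: 14 (2R,3R,5R)-5-bromo-2-[(1S,3R,4R)-3-bromo-4-hydroxy-4-methylcyclohexyl]-2,6,6-trimethyloxan-3-ol
Conditions: NBS (1.1 equiv), acetone–H2O (4:1), 0 °C
Reagents that add atoms: N-bromosuccinimide O=C1CCC(=O)N1Br; water O
Why: Bromohydrin formation: bromonium formation is reversible and only the ion anti to the equatorial C-1′ substituent can be opened by water at the tertiary carbon through a chair-like trans-diaxial transition state (Fürst–Plattner rule), which should give the axial C-3′ bromide and axial C-4′ hydroxyl.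

**Step 9**
Reactants: 14 (2R,3R,5R)-5-bromo-2-[(1S,3R,4R)-3-bromo-4-hydroxy-4-methylcyclohexyl]-2,6,6-trimethyloxan-3-ol
Product: 15 (2R,3R,5R)-5-bromo-2,6,6-trimethyl-2-[(1S,3S,6R)-6-methyl-7-oxabicyclo[4.1.0]heptan-3-yl]oxan-3-ol (epoxide oxygen cis to the oxanyl group)
Conditions: K2CO3, MeOH, rt
Reagents that add atoms: none
Why: Intramolecular Williamson closure of the trans-diaxial bromohydrin gives the epoxide on the face syn to the oxanyl group, with inversion at C-3′.

**Step 10**
Reactants: 15 (2R,3R,5R)-5-bromo-2,6,6-trimethyl-2-[(1S,3S,6R)-6-methyl-7-oxabicyclo[4.1.0]heptan-3-yl]oxan-3-ol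
Product: 16 (2R,3R,5R)-5-bromo-2-[(1S,3R,4R)-3-chloro-4-hydroxy-4-methylcyclohexyl]-2,6,6-trimethyloxan-3-ol
Conditions: HCl (1 M in Et2O, 1.1 equiv), CH2Cl2, −20 °C
Reagents that add atoms: hydrogen chloride Cl
Why: Acid-promoted epoxide opening by chloride at the secondary carbon C-3′ with inversion, the only trans-diaxial (Fürst–Plattner) mode open to this epoxide, as found for the analogous 4-substituted 1-methylcyclohexene oxides of the terpene series.

**Step 11**
Reactants: 16 (2R,3R,5R)-5-bromo-2-[(1S,3R,4R)-3-chloro-4-hydroxy-4-methylcyclohexyl]-2,6,6-trimethyloxan-3-ol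
Product: 17 (2R,3R,5R)-5-bromo-2-[(1S,3R,4R)-4-bromo-3-chloro-4-methylcyclohexyl]-2,6,6-trimethyloxan-3-ol (halogens trans-diaxial)
Conditions: HBr (gas), CH2Cl2, −40 to −20 °C, short contact
Reagents that add atoms: hydrogen bromide Br
Why: SN1 substitution of the tertiary alcohol with retention: the anti-periplanar axial chlorine bridges the C-4′ cation and bromide enters axially on the face the hydroxyl left, while the low temperature spares the acid-sensitive oxane.

**Step 12**
Reactants: 17 (2R,3R,5R)-5-bromo-2-[(1S,3R,4R)-4-bromo-3-chloro-4-methylcyclohexyl]-2,6,6-trimethyloxan-3-ol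
Product: 18 caespitol, (2R,3R,5R)-5-bromo-2-[(1S,3S,4S)-3-bromo-4-chloro-4-methylcyclohexyl]-2,6,6-trimethyloxan-3-ol
Conditions: PhCl, 100 °C, sealed tube, dark
Reagents that add atoms: none
Why: Thermal diaxial-to-diequatorial 1,2-interchange of a vicinal dihalide (dyotropic shift through a bridged ion pair, the reaction type known from steroidal trans-diaxial dihalides): each halogen migrates on its own face, so bromine should arrive equatorial at C-3′ cis to the oxanyl group and chlorine equatorial at C-4′, the product pairing a tertiary C–Cl with a secondary C–Br bond.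

**Compound list**

1 | 6-methylhept-5-en-2-one | CC(=O)CCC=C(C)C | starting material
2 | (3R)-6-methyl-3-[(phenylamino)oxy]hept-5-en-2-one | CC(=O)[C@H](ONc1ccccc1)CC=C(C)C | intermediate
3 | (3R)-3-hydroxy-6-methylhept-5-en-2-one | CC(=O)[C@H](O)CC=C(C)C | intermediate
4 | ethynylmagnesium bromide | C#C[Mg]Br | starting material
5 | (3R,4R)-3,7-dimethyloct-6-en-1-yne-3,4-diol | C#C[C@@](C)(O)[C@H](O)CC=C(C)C | intermediate
6 | carbon monoxide | [C-]#[O+] | starting material
7 | (4R,5R)-4-hydroxy-4-methyl-3-methylidene-5-(3-methylbut-2-en-1-yl)oxolan-2-one | C=C1C(=O)O[C@H](CC=C(C)C)[C@]1(C)O | intermediate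
8 | (3aR,6R,7aR)-6-bromo-3a,5,5-trimethyl-3-methylidenehexahydro-2H-furo[3,2-b]pyran-2-one | CC1(C)O[C@]2(C)C(=C)C(=O)O[C@@H]2C[C@H]1Br | intermediate
9 | isoprene (2-methylbuta-1,3-diene) | C=CC(C)=C | starting material
10 | (3R,3aR,6R,7aR)-6-bromo-3a,4′,5,5-tetramethylhexahydrospiro[furo[3,2-b]pyran-3,1′-cyclohex[3]en]-2-one | CC1(C)O[C@]2(C)[C@]3(CCC(C)=CC3)C(=O)O[C@@H]2C[C@H]1Br | intermediate
11 | (3R,3aR,6R,7aR)-6-bromo-3a,4′,5,5-tetramethylhexahydrospiro[furo[3,2-b]pyran-3,1′-cyclohex[3]en]-2-ol (both anomers) | CC1(C)O[C@]2(C)[C@]3(CCC(C)=CC3)C(O)O[C@@H]2C[C@H]1Br | intermediate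
12 | (1R)-1-[(2R,3R,5R)-5-bromo-3-hydroxy-2,6,6-trimethyloxan-2-yl]-4-methylcyclohex-3-ene-1-carbaldehyde | CC1(C)O[C@](C)([C@@]2(C=O)CCC(C)=CC2)[C@H](O)C[C@H]1Br | intermediate
13 | (2R,3R,5R)-5-bromo-2,6,6-trimethyl-2-[(1S)-4-methylcyclohex-3-en-1-yl]oxan-3-ol | CC1(C)O[C@](C)([C@H]2CCC(C)=CC2)[C@H](O)C[C@H]1Br | intermediate
14 | (2R,3R,5R)-5-bromo-2-[(1S,3R,4R)-3-bromo-4-hydroxy-4-methylcyclohexyl]-2,6,6-trimethyloxan-3-ol | CC1(C)O[C@](C)([C@H]2CC[C@@](C)(O)[C@H](Br)C2)[C@H](O)C[C@H]1Br | intermediate
15 | (2R,3R,5R)-5-bromo-2,6,6-trimethyl-2-[(1S,3S,6R)-6-methyl-7-oxabicyclo[4.1.0]heptan-3-yl]oxan-3-ol | CC1(C)O[C@](C)([C@H]2CC[C@@]3(C)O[C@H]3C2)[C@H](O)C[C@H]1Br | intermediate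
16 | (2R,3R,5R)-5-bromo-2-[(1S,3R,4R)-3-chloro-4-hydroxy-4-methylcyclohexyl]-2,6,6-trimethyloxan-3-ol | CC1(C)O[C@](C)([C@H]2CC[C@@](C)(O)[C@H](Cl)C2)[C@H](O)C[C@H]1Br | intermediate
17 | (2R,3R,5R)-5-bromo-2-[(1S,3R,4R)-4-bromo-3-chloro-4-methylcyclohexyl]-2,6,6-trimethyloxan-3-ol | CC1(C)O[C@](C)([C@H]2CC[C@@](C)(Br)[C@H](Cl)C2)[C@H](O)C[C@H]1Br | intermediate
18 | caespitol, (2R,3R,5R)-5-bromo-2-[(1S,3S,4S)-3-bromo-4-chloro-4-methylcyclohexyl]-2,6,6-trimethyloxan-3-ol | CC1(C)O[C@](C)([C@H]2CC[C@](C)(Cl)[C@@H](Br)C2)[C@H](O)C[C@H]1Br | target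

**Step count and risks**

Total steps: 12. Longest linear sequence: 12 steps (1 to 18).

Steps most likely to fail:

Step 12. The halogen interchange may stop at an unfavourable equilibrium, ionisation of the tertiary bromide may end in loss of HBr instead of return of the halide, or the β-bromo ether of the oxane may start to rearrange at the temperature needed. The fallback is a one-step anti addition of bromine chloride to the alkene (Bu4NBrCl2, CH2Cl2, −78 °C). It sets out from 13 and comes back to the route at 18. The bromonium ion on the face syn to the oxanyl group, opened by chloride at the tertiary carbon, gives 18 directly. The ion on the other face gives the trans-diaxial diastereomer (2R,3R,5R)-5-bromo-2-[(1S,3R,4R)-3-bromo-4-chloro-4-methylcyclohexyl]-2,6,6-trimethyloxan-3-ol F1, which is expected to predominate and would be removed by chromatography. Any 17 formed alongside is the substrate of step 12.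

Step 7. The tertiary alkyl–rhodium intermediate may undergo β-hydride elimination, or the neopentyl-type aldehyde, present mainly as the lactol, may fail to add to rhodium. The fallback is a thiol-catalysed radical-chain decarbonylation (t-C12H25SH, di-tert-butyl peroxide, PhCl, 130 °C). It sets out from 11, passes through 12 and comes back to the route at 13. The acyl radical loses carbon monoxide and the thiol reduces the tertiary C-1′ radical. Because that radical is planar, stereocontrol at C-1′ is lost, and 13 would have to be separated from its C-1′ epimer (2R,3R,5R)-5-bromo-2,6,6-trimethyl-2-[(1R)-4-methylcyclohex-3-en-1-yl]oxan-3-ol F2.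

Step 5. Bond formation at the dienophile carbon flanked by a quaternary centre may be too slow, or facial selectivity at the spiro carbon may be poor. The fallback sets out from 8 and comes back to the route at 10. Cycloaddition of 8 with the more reactive 2-(trimethylsilyloxy)buta-1,3-diene would give 6-bromo-3a,5,5-trimethyl-4′-(trimethylsilyloxy)hexahydrospiro[furo[3,2-b]pyran-3,1′-cyclohex[3]en]-2-one F3 (either spiro epimer). Acidic work-up would give (3aR,6R,7aR)-6-bromo-3a,5,5-trimethylhexahydrospiro[furo[3,2-b]pyran-3,1′-cyclohexane]-2,4′-dione F4. Its cyclohexanone ring is symmetrical, so the spiro carbon is no longer stereogenic and the face of attack no longer matters. Group-selective deprotonation under reagent control (lithium bis[(R)-1-phenylethyl]amide or its antipode, LiCl, THF, −78 °C) and trapping with PhNTf2 would then give (3R,3aR,6R,7aR)-6-bromo-3a,5,5-trimethyl-2-oxohexahydrospiro[furo[3,2-b]pyran-3,1′-cyclohex[3]en]-4′-yl trifluoromethanesulfonate F5. The lactone has no α-hydrogen and is safe from the base. Coupling with MeMgBr under Fe(acac)3 catalysis (THF, −30 °C) would give 10.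

**Further compounds**

F1 | step 12 | (2R,3R,5R)-5-bromo-2-[(1S,3R,4R)-3-bromo-4-chloro-4-methylcyclohexyl]-2,6,6-trimethyloxan-3-ol | CC1(C)O[C@](C)([C@H]2CC[C@@](C)(Cl)[C@H](Br)C2)[C@H](O)C[C@H]1Br
F2 | step 7 | (2R,3R,5R)-5-bromo-2,6,6-trimethyl-2-[(1R)-4-methylcyclohex-3-en-1-yl]oxan-3-ol | CC1(C)O[C@](C)([C@@H]2CCC(C)=CC2)[C@H](O)C[C@H]1Br
F3 | step 5 | 6-bromo-3a,5,5-trimethyl-4′-(trimethylsilyloxy)hexahydrospiro[furo[3,2-b]pyran-3,1′-cyclohex[3]en]-2-one | CC1(C)O[C@]2(C)C3(CCC(O[Si](C)(C)C)=CC3)C(=O)O[C@@H]2C[C@H]1Br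
F4 | step 5 | (3aR,6R,7aR)-6-bromo-3a,5,5-trimethylhexahydrospiro[furo[3,2-b]pyran-3,1′-cyclohexane]-2,4′-dione | CC1(C)O[C@]2(C)C3(CCC(=O)CC3)C(=O)O[C@@H]2C[C@H]1Br
F5 | step 5 | (3R,3aR,6R,7aR)-6-bromo-3a,5,5-trimethyl-2-oxohexahydrospiro[furo[3,2-b]pyran-3,1′-cyclohex[3]en]-4′-yl trifluoromethanesulfonate | CC1(C)O[C@]2(C)[C@]3(CCC(OS(=O)(=O)C(F)(F)F)=CC3)C(=O)O[C@@H]2C[C@H]1Br
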